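**Retrosynthetic overview**
1. Target acid ⇐ its tert-butyl ester; the 1,2-dioxan-3-ol (the only ring, formed last) ⇐ spontaneous hemiketalisation of a γ-hydroperoxy β-keto ester.
2. Tertiary C6–OO bond ⇐ Co-catalysed Markovnikov peroxysilylation of a C6 exo-methylene; C3 ketone ⇐ oxidation of an aldol carbinol.
3. Key C2–C3 bond ⇐ intermolecular aldol of the lithium enolate of tert-butyl acetate with the α-methyl aldehyde carrying C3–C16.
4. C4 stereocentre ⇐ Evans alkylation of (S)-4-benzyl-3-propanoyloxazolidinone with a 2-substituted allyl bromide.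
5. Allyl bromide with the side-chain stereocentre ⇐ (S)-citronellol: Cu-catalysed coupling with 6-phenylhexyl Grignard, ozonolysis, α-methylenation.

Assumption: no dependable method sets the tertiary peroxide centre C6 selectively, so it is formed as a roughly 1:1 pair and the (6S) isomer is isolated by chromatography after ring closure; all other centres come from the chiral pool, the auxiliary or thermodynamic control.

**Step 1**
Reactants: 1 (S)-citronellol
Product: 2 (3S)-3,7-dimethyloct-6-en-1-yl 4-methylbenzenesulfonate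
Conditions: TsCl, Et3N, DMAP (cat.), CH2Cl2, 0 °C → rt
Reagents that add atoms: p-toluenesulfonyl chloride, Cc1ccc(cc1)S(=O)(=O)Cl
Why: Standard O-sulfonylation of a primary alcohol; the stereocentre is remote and untouched.

**Step 2**
Reactants: 2 (3S)-3,7-dimethyloct-6-en-1-yl tosylate; 3 (6-bromohexyl)benzene
Product: 5 [(9R)-9,13-dimethyltetradec-12-en-1-yl]benzene, via (6-phenylhexyl)magnesium bromide 4 (not isolated)
Conditions: Mg, THF, 40 °C; then 2, Li2CuCl4 (5 mol %), THF, −78 °C → rt
Reagents that add atoms: none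
Why: Copper-catalysed sp3–sp3 Grignard/tosylate cross-coupling (Kochi–Schlosser type) extends the chain to (CH2)8Ph without touching the stereocentre (descriptor changes to R by priority only).

**Step 3**
Reactants: 5 [(9R)-9,13-dimethyltetradec-12-en-1-yl]benzene
Product: 7 (4R)-4-methyl-12-phenyldodecanal, via secondary ozonide 6 (not isolated)
Conditions: O3, CH2Cl2, −78 °C (Sudan III end-point); then PPh3, −78 °C → rt
Reagents that add atoms: ozone, [O-][O+]=O
Why: Ozonolysis cleaves the electron-rich trisubstituted alkene far faster than the arene, and PPh3 reduces the ozonide to the aldehyde.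

**Step 4**
Reactants: 7 (4R)-4-methyl-12-phenyldodecanal
Product: 8 (4R)-4-methyl-2-methylidene-12-phenyldodecanal
Conditions: 37% aq. CH2O, pyrrolidine (10 mol %), EtCO2H (10 mol %), i-PrOH, 45 °C
Reagents that add atoms: formaldehyde, C=O
Why: Amine-catalysed Mannich-type α-methylenation (enamine plus iminium, then β-elimination) gives the 2-substituted acrolein; there is no stereocentre α to the aldehyde to lose.

**Step 5**
Reactants: 8 (4R)-4-methyl-2-methylidene-12-phenyldodecanal
Product: 9 (4R)-4-methyl-2-methylidene-12-phenyldodecan-1-ol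
Conditions: NaBH4, CeCl3·7H2O, MeOH, 0 °C
Reagents that add atoms: none
Why: Luche reduction gives clean 1,2-reduction of the enal to the allylic alcohol.

**Step 6**
Reactants: 9 (4R)-4-methyl-2-methylidene-12-phenyldodecan-1-ol
Product: 10 [(9R)-11-(bromomethyl)-9-methyldodec-11-en-1-yl]benzene
Conditions: CBr4, PPh3, CH2Cl2, 0 °C
Reagents that add atoms: carbon tetrabromide, BrC(Br)(Br)Br
Why: Appel bromination of a primary allylic alcohol under neutral conditions; the allyl system is symmetric about the transposition, so SN2/SN2′ give the same bromide.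

**Step 7**
Reactants: 11 (4S)-4-benzyl-3-propanoyl-1,3-oxazolidin-2-one; 10 allylic bromide
Product: 13 (4S)-4-benzyl-3-[(2R,6R)-2,6-dimethyl-4-methylidene-14-phenyltetradecanoyl]-1,3-oxazolidin-2-one, via sodium Z-enolate 12 (not isolated)
Conditions: NaHMDS, THF, −78 °C; then 10, −78 → −40 °C
Reagents that add atoms: none
Why: Evans asymmetric alkylation: the chelated Z-enolate is alkylated by the reactive allylic bromide on the face opposite the benzyl group, setting the future ring C4 as R (dr typically >95:5, minor isomer removed by chromatography).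

**Step 8**
Reactants: 13 alkylated imide
Product: 14 (2R,6R)-2,6-dimethyl-4-methylidene-14-phenyltetradecan-1-ol
Conditions: LiBH4, MeOH (1 equiv), Et2O, 0 °C
Reagents that add atoms: none
Why: Reductive cleavage of the N-acyl oxazolidinone at the exocyclic carbonyl gives the primary alcohol without epimerisation and returns the auxiliary.

**Step 9**
Reactants: 14 (2R,6R)-alcohol
Product: 15 (2R,6R)-2,6-dimethyl-4-methylidene-14-phenyltetradecanal
Conditions: DMP, NaHCO3, CH2Cl2, 0 °C → rt (used crude at once)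
Reagents that add atoms: none
Why: Buffered Dess–Martin oxidation is mild enough to keep the α-methyl aldehyde configurationally intact.

**Step 10**
Reactants: 15 (2R,6R)-aldehyde; 16 tert-butyl acetate
Product: 18 tert-butyl (4R,8R)-3-hydroxy-4,8-dimethyl-6-methylidene-16-phenylhexadecanoate (both C3 epimers), via lithium enolate of tert-butyl acetate 17 (not isolated)
Conditions: LDA, THF, −78 °C; then 15, −78 °C; H2O quench
Reagents that add atoms: none
Why: Intermolecular acetate aldol addition of a preformed lithium ester enolate is fast and irreversible at −78 °C and joins the C1–C2 unit to the C3–C16 chain without epimerising C4; the new carbinol centre is oxidised later, so its configuration is irrelevant.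

**Step 11**
Reactants: 18 β-hydroxy ester
Product: 19 tert-butyl (4R,8R)-3-hydroxy-4,6,8-trimethyl-16-phenyl-6-[(triethylsilyl)peroxy]hexadecanoate (epimers at C3 and C6)
Conditions: Co(thd)2 (10 mol %), Et3SiH, O2 (1 atm), ClCH2CH2Cl, rt
Reagents that add atoms: dioxygen, O=O; triethylsilane, CC[SiH](CC)CC
Why: Mukaiyama–Isayama peroxysilylation: Co–H hydrogen-atom transfer gives the Markovnikov tertiary radical at C6, which traps O2 and is silylated; alcohols and esters are tolerated, and C6 forms with no facial control (about 1:1).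

**Step 12**
Reactants: 19 silylperoxy hydroxy ester
Product: 20 tert-butyl (4R,8R)-4,6,8-trimethyl-3-oxo-16-phenyl-6-[(triethylsilyl)peroxy]hexadecanoate (C6 epimers)
Conditions: DMP, NaHCO3, CH2Cl2, 0 °C
Reagents that add atoms: none
Why: Dess–Martin oxidation of the β-hydroxy ester to the β-keto ester leaves the silyl peroxide untouched; the keto ester enolises toward C2, so C4 is not scrambled.

**Step 13**
Reactants: 20 silylperoxy β-keto ester
Product: 22 tert-butyl 2-[(3S,4R,6S)-3-hydroxy-4,6-dimethyl-6-[(2R)-2-methyl-10-phenyldecyl]-1,2-dioxan-3-yl]acetate, via free hydroperoxy keto ester 21 (not isolated)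
Conditions: 48% aq. HF, MeCN, 0 °C; SiO2 chromatography to remove the 6R epimer
Reagents that add atoms: none
Why: Desilylation frees the γ-hydroperoxide, which closes on the C3 ketone to the six-membered peroxyhemiketal. C3 is set thermodynamically (S: anomeric OH axial, cis to the equatorial 4-methyl), and the rigid ring lets the (6S) diastereomer, with its side chain equatorial and cis to 4-Me, be separated and assigned by NOE.

**Step 14**
Reactants: 22 tert-butyl ester
Product: 23 2-[(3S,4R,6S)-3-hydroxy-4,6-dimethyl-6-[(2R)-2-methyl-10-phenyldecyl]-1,2-dioxan-3-yl]acetic acid (target)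
Conditions: TFA/CH2Cl2 1:4, 0 °C; evaporate cold
Reagents that add atoms: none
Why: Acidolysis of the tert-butyl ester (loss of isobutene) is much faster than ionisation of the weakly basic peroxide oxygens, and the closed hemiketal protects the latent β-keto acid from decarboxylation.

**Compound list**
1 | (S)-citronellol, (3S)-3,7-dimethyloct-6-en-1-ol | C[C@H](CCO)CCC=C(C)C | starting material
2 | (3S)-3,7-dimethyloct-6-en-1-yl 4-methylbenzenesulfonate | C[C@H](CCOS(=O)(=O)c1ccc(C)cc1)CCC=C(C)C | intermediate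
3 | (6-bromohexyl)benzene | BrCCCCCCc1ccccc1 | starting material
4 | (6-phenylhexyl)magnesium bromide | Br[Mg]CCCCCCc1ccccc1 | intermediate
5 | [(9R)-9,13-dimethyltetradec-12-en-1-yl]benzene | C[C@H](CCCCCCCCc1ccccc1)CCC=C(C)C | intermediate
6 | 3,3-dimethyl-5-[(3R)-3-methyl-11-phenylundecyl]-1,2,4-trioxolane (ozonide, mixture at the ring CH) | C[C@H](CCCCCCCCc1ccccc1)CCC1OOC(C)(C)O1 | intermediate
7 | (4R)-4-methyl-12-phenyldodecanal | C[C@H](CCCCCCCCc1ccccc1)CCC=O | intermediate
8 | (4R)-4-methyl-2-methylidene-12-phenyldodecanal | C[C@H](CCCCCCCCc1ccccc1)CC(=C)C=O | intermediate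
9 | (4R)-4-methyl-2-methylidene-12-phenyldodecan-1-ol | C[C@H](CCCCCCCCc1ccccc1)CC(=C)CO | intermediate
10 | [(9R)-11-(bromomethyl)-9-methyldodec-11-en-1-yl]benzene | C[C@H](CCCCCCCCc1ccccc1)CC(=C)CBr | intermediate
11 | (4S)-4-benzyl-3-propanoyl-1,3-oxazolidin-2-one | CCC(=O)N1[C@@H](Cc2ccccc2)COC1=O | starting material
12 | sodium (Z)-enolate of 11 | [Na+].C/C=C(\[O-])N1[C@@H](Cc2ccccc2)COC1=O | intermediate
13 | (4S)-4-benzyl-3-[(2R,6R)-2,6-dimethyl-4-methylidene-14-phenyltetradecanoyl]-1,3-oxazolidin-2-one | C[C@H](CCCCCCCCc1ccccc1)CC(=C)C[C@@H](C)C(=O)N1[C@@H](Cc2ccccc2)COC1=O | intermediate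
14 | (2R,6R)-2,6-dimethyl-4-methylidene-14-phenyltetradecan-1-ol | C[C@H](CCCCCCCCc1ccccc1)CC(=C)C[C@@H](C)CO | intermediate
15 | (2R,6R)-2,6-dimethyl-4-methylidene-14-phenyltetradecanal | C[C@H](CCCCCCCCc1ccccc1)CC(=C)C[C@@H](C)C=O | intermediate
16 | tert-butyl acetate | CC(=O)OC(C)(C)C | starting material
17 | lithium 1-(tert-butoxy)ethen-1-olate | [Li+].[O-]C(=C)OC(C)(C)C | intermediate
18 | tert-butyl (4R,8R)-3-hydroxy-4,8-dimethyl-6-methylidene-16-phenylhexadecanoate (C3 epimers) | C[C@H](CCCCCCCCc1ccccc1)CC(=C)C[C@@H](C)C(O)CC(=O)OC(C)(C)C | intermediate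
19 | tert-butyl (4R,8R)-3-hydroxy-4,6,8-trimethyl-16-phenyl-6-[(triethylsilyl)peroxy]hexadecanoate (C3 and C6 epimers) | C[C@H](CCCCCCCCc1ccccc1)CC(C)(OO[Si](CC)(CC)CC)C[C@@H](C)C(O)CC(=O)OC(C)(C)C | intermediate
20 | tert-butyl (4R,8R)-4,6,8-trimethyl-3-oxo-16-phenyl-6-[(triethylsilyl)peroxy]hexadecanoate (C6 epimers) | C[C@H](CCCCCCCCc1ccccc1)CC(C)(OO[Si](CC)(CC)CC)C[C@@H](C)C(=O)CC(=O)OC(C)(C)C | intermediate
21 | tert-butyl (4R,8R)-6-hydroperoxy-4,6,8-trimethyl-3-oxo-16-phenylhexadecanoate (C6 epimers) | C[C@H](CCCCCCCCc1ccccc1)CC(C)(OO)C[C@@H](C)C(=O)CC(=O)OC(C)(C)C | intermediate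
22 | tert-butyl 2-[(3S,4R,6S)-3-hydroxy-4,6-dimethyl-6-[(2R)-2-methyl-10-phenyldecyl]-1,2-dioxan-3-yl]acetate | C[C@H](CCCCCCCCc1ccccc1)C[C@@]1(C)C[C@@H](C)[C@](O)(CC(=O)OC(C)(C)C)OO1 | intermediate
23 | 2-[(3S,4R,6S)-3-hydroxy-4,6-dimethyl-6-[(2R)-2-methyl-10-phenyldecyl]-1,2-dioxan-3-yl]acetic acid | C[C@H](CCCCCCCCc1ccccc1)C[C@@]1(C)C[C@@H](C)[C@](O)(CC(=O)O)OO1 | target

**Totals**
Total steps: 14. Longest linear sequence: 14 steps (1 → 23).

**Three steps most likely to fail**

Step 11 (peroxysilylation of the hydroxy ester). The free carbinol may slow the cobalt cycle or favour reduction and hydration products, and four isomers must be followed. Fallback: change the order of the redox events. Set out from 18 and oxidise it first (DMP, NaHCO3, CH2Cl2) to tert-butyl (4R,8R)-4,8-dimethyl-6-methylidene-3-oxo-16-phenylhexadecanoate F1. Run the Co(thd)2/Et3SiH/O2 peroxysilylation on this keto ester, which has no carbinol and gives only the two C6 isomers. This gives 20 directly, where the route is rejoined and step 12 falls away.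

Step 13 (ring closure and separation of the C6 epimers). The hemiketals can ring-open on silica and may co-elute. Fallback: separate as locked peroxyketals. Set out from 20 and treat it with catalytic TsOH in dry MeOH (0 °C → rt). Desilylation via 21 and ketalisation give tert-butyl 2-[(3S,4R,6S)-3-methoxy-4,6-dimethyl-6-[(2R)-2-methyl-10-phenyldecyl]-1,2-dioxan-3-yl]acetate F2, which cannot ring-open and is separated from its 6R epimer. TFA/H2O/CH2Cl2 at 0 °C then hydrolyses the methyl peroxyketal and the tert-butyl ester together and comes back to the route at 23.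

Step 14 (acidolysis next to a peroxyhemiketal and latent β-keto acid). Cold TFA could cause dehydration, C6–O ionisation or decarboxylation. Fallback: carry an ester that is removed enzymatically at neutral pH. Set out from 15 and use methyl acetate in the aldol:
- LDA gives lithium 1-methoxyethen-1-olate F3, and the aldol gives methyl (4R,8R)-3-hydroxy-4,8-dimethyl-6-methylidene-16-phenylhexadecanoate F4.
- Peroxysilylation as in step 11 gives methyl (4R,8R)-3-hydroxy-4,6,8-trimethyl-16-phenyl-6-[(triethylsilyl)peroxy]hexadecanoate F5.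
- DMP gives methyl (4R,8R)-4,6,8-trimethyl-3-oxo-16-phenyl-6-[(triethylsilyl)peroxy]hexadecanoate F6.
- HF/MeCN gives, via methyl (4R,8R)-6-hydroperoxy-4,6,8-trimethyl-3-oxo-16-phenylhexadecanoate F7, the hemiketal methyl 2-[(3S,4R,6S)-3-hydroxy-4,6-dimethyl-6-[(2R)-2-methyl-10-phenyldecyl]-1,2-dioxan-3-yl]acetate F8 after removal of the 6R epimer.
- Pig-liver esterase in pH 7 phosphate buffer with 10% acetone at rt cleaves the methyl ester without acid or base and returns to the route at 23.

**Further compounds**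
F1 | step 11 | tert-butyl (4R,8R)-4,8-dimethyl-6-methylidene-3-oxo-16-phenylhexadecanoate | C[C@H](CCCCCCCCc1ccccc1)CC(=C)C[C@@H](C)C(=O)CC(=O)OC(C)(C)C
F2 | step 13 | tert-butyl 2-[(3S,4R,6S)-3-methoxy-4,6-dimethyl-6-[(2R)-2-methyl-10-phenyldecyl]-1,2-dioxan-3-yl]acetate | C[C@H](CCCCCCCCc1ccccc1)C[C@@]1(C)C[C@@H](C)[C@](OC)(CC(=O)OC(C)(C)C)OO1
F3 | step 14 | lithium 1-methoxyethen-1-olate | [Li+].[O-]C(=C)OC
F4 | step 14 | methyl (4R,8R)-3-hydroxy-4,8-dimethyl-6-methylidene-16-phenylhexadecanoate (C3 epimers) | C[C@H](CCCCCCCCc1ccccc1)CC(=C)C[C@@H](C)C(O)CC(=O)OC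
F5 | step 14 | methyl (4R,8R)-3-hydroxy-4,6,8-trimethyl-16-phenyl-6-[(triethylsilyl)peroxy]hexadecanoate (C3 and C6 epimers) | C[C@H](CCCCCCCCc1ccccc1)CC(C)(OO[Si](CC)(CC)CC)C[C@@H](C)C(O)CC(=O)OC
F6 | step 14 | methyl (4R,8R)-4,6,8-trimethyl-3-oxo-16-phenyl-6-[(triethylsilyl)peroxy]hexadecanoate (C6 epimers) | C[C@H](CCCCCCCCc1ccccc1)CC(C)(OO[Si](CC)(CC)CC)C[C@@H](C)C(=O)CC(=O)OC
F7 | step 14 | methyl (4R,8R)-6-hydroperoxy-4,6,8-trimethyl-3-oxo-16-phenylhexadecanoate (C6 epimers) | C[C@H](CCCCCCCCc1ccccc1)CC(C)(OO)C[C@@H](C)C(=O)CC(=O)OC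
F8 | step 14 | methyl 2-[(3S,4R,6S)-3-hydroxy-4,6-dimethyl-6-[(2R)-2-methyl-10-phenyldecyl]-1,2-dioxan-3-yl]acetate | C[C@H](CCCCCCCCc1ccccc1)C[C@@]1(C)C[C@@H](C)[C@](O)(CC(=O)OC)OO1
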